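**Assumption:** the target has no sp3 stereocentres. "Single enantiomer" therefore reduces to the two (E)-enones, which come from (E)-4-acetoxycinnamic acid and are never isomerised.

## Retrosynthetic overview
1. Remove the two aryl acetates, which are protecting groups on the 4-OH of each cinnamoyl ring. This leaves a bis-chalcone in which both 2'-hydroxychalcone units are made in a single operation. The operation is a two-fold direct BF3-promoted ortho-cinnamoylation (Nencki-type) of bisphenol 4 with (E)-4-acetoxycinnamic acid. It replaces the usual acetophenone, Claisen–Schmidt sequence.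
2. Bisphenol 4 comes from Dakin/Baeyer–Villiger conversion of the aldehyde in 3 to a phenol. This unmasks the ring-A phenol, whose OH ends up para to the ether oxygen.
3. Diaryl ether 3 comes from SNAr of excess resorcinol on 4-fluoro-3-methoxybenzaldehyde. The para-CHO group activates the C–F bond.
4. No rings are constructed; all arenes are commercial. The order of events is ether C–O bond, then phenol unmasking, then both acyl-enone units, then deprotection.

## Route

**Step 1**
Reactants: 1 (4-fluoro-3-methoxybenzaldehyde); 2 (resorcinol, 4 equiv)
Product: 3 (4-(3-hydroxyphenoxy)-3-methoxybenzaldehyde)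
Conditions: K2CO3, DMF, 120 °C, 12 h
Reagents that add atoms: none
Why: SNAr (addition–elimination) at the C–F bond para to CHO; a large excess of resorcinol favours mono-arylation, and no stereocentre is formed.

**Step 2**
Reactants: 3
Product: 4 (4-(3-hydroxyphenoxy)-3-methoxyphenol)
Conditions: (i) mCPBA (1.2 equiv), CH2Cl2, 0 °C to rt; (ii) K2CO3, MeOH, rt, degassed
Reagents that add atoms: mCPBA, OOC(=O)c1cccc(Cl)c1 (supplies the oxygen inserted between the ring and CHO)
Why: Dakin/Baeyer–Villiger oxidation, in which the ring para to the aryloxy group and meta to OMe migrates in preference to H. This gives the aryl formate, which is cleaved in situ to the phenol, placing OH para to the ether oxygen. The formate also keeps the electron-rich phenol from being over-oxidised to a quinone.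

**Step 3**
Reactants: 4; 5 ((E)-4-acetoxycinnamic acid, 2.4 equiv)
Product: 6 (bis-chalcone diacetate)
Conditions: BF3·OEt2 (neat, about 10 equiv), 75 °C, 6 h; workup with aq NaOAc, 60 °C, to cleave the BF2 chelates
Reagents that add atoms: none
Why: Nencki-type Friedel–Crafts acylation, directed ortho to the free phenol by phenol–BF2 chelation, and para to the alkoxy group on each ring.
Proposed new method: two-fold direct cinnamoylation of a bisphenol diaryl ether, to give both 2'-hydroxychalcones at once with the (E)-geometry carried in from 5. The mechanism is an acyloxy-BF2 mixed anhydride or acylium attacking the carbon ortho to OH and para to OR. The resulting 2'-hydroxychalcone is held as its BF2 chelate, which suppresses oxa-Michael cyclisation to the flavanone and deactivates the ring to further acylation. The closest known reactions are BF3/AcOH conversion of 3-methoxyphenol to paeonol and direct BF3-mediated acylation of resorcinol with cinnamic acids.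

**Step 4**
Reactants: 6
Product: 7 (target)
Conditions: K2CO3, MeOH–THF, 0 °C, 30 min; then 1 M HCl to pH 3, 0 °C
Reagents that add atoms: none
Why: Transesterification cleaves the aryl acetates selectively. The chelated 2'-OH groups, the OMe, the diaryl ether and the (E)-enones are untouched, and the deprotonated 4-hydroxychalcone is a stable push-pull phenoxide that resists flavanone cyclisation.

## Compound list
1 | 4-fluoro-3-methoxybenzaldehyde | COc1cc(C=O)ccc1F | starting material
2 | resorcinol | Oc1cccc(O)c1 | starting material
3 | 4-(3-hydroxyphenoxy)-3-methoxybenzaldehyde | COc1cc(C=O)ccc1Oc1cccc(O)c1 | intermediate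
4 | 4-(3-hydroxyphenoxy)-3-methoxyphenol | COc1cc(O)ccc1Oc1cccc(O)c1 | intermediate
5 | (E)-4-acetoxycinnamic acid | CC(=O)Oc1ccc(/C=C/C(=O)O)cc1 | starting material
6 | bis-chalcone diacetate | COc1cc(O)c(C(=O)/C=C/c2ccc(OC(C)=O)cc2)cc1Oc1ccc(C(=O)/C=C/c2ccc(OC(C)=O)cc2)c(O)c1 | intermediate
7 | target | COc1cc(O)c(C(=O)/C=C/c2ccc(O)cc2)cc1Oc1ccc(C(=O)/C=C/c2ccc(O)cc2)c(O)c1 | target

**Atom check:** 4 (C13H12O4) + 2 × 5 (C11H10O4) − 2 H2O = 6 (C35H28O10). Removing two acetyl groups (2 × C2H2O) gives 7, C31H24O8, which matches the target.

**Regiochemistry check:** in ring A, acylation at C6 of 4 is ortho to OH and para to OMe, with OAr para to the phenol OH. In ring B, acylation is ortho to OH and para to OAr. Both match the target SMILES.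

**Total step count:** 4
**Longest linear sequence:** 4 (1 → 3 → 4 → 6 → 7)

## Three steps most likely to fail
1. **Step 3 (double Friedel–Crafts cinnamoylation).** It may give incomplete conversion, a regioisomeric 4-acyl-3-aryloxyphenol, flavanone formation, or hydroarylation of the cinnamic double bond.
   Fallback: change the approach to Nencki acetylation of 4 (AcOH, BF3·OEt2) to the bis-acetophenone. Then run a double Claisen–Schmidt with 4-(MOMO)benzaldehyde (KOH, EtOH) and remove the MOM groups (HCl, MeOH).
2. **Step 2 (Dakin/Baeyer–Villiger).** The aldehyde could be oxidised to the carboxylic acid instead, or the electron-rich 4-aryloxyphenol could be over-oxidised to a quinone.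
   Fallback: skip the oxidation by making 4 through an Ullmann coupling (CuI, N,N-dimethylglycine, Cs2CO3) of 3-benzyloxyphenol with benzyl-protected 4-iodo-3-methoxyphenol, then hydrogenolysis (H2, Pd/C).
3. **Step 1 (SNAr).** The ortho-OMe group deactivates the fluoroarene, and resorcinol can give the bis-ether.
   Fallback: a Chan–Lam coupling (Cu(OAc)2, pyridine, air) of vanillin with 3-benzyloxyphenylboronic acid, then Dakin oxidation and hydrogenolysis to reach 4.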